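# Proposed total synthesis of Agrimol C by head-to-tail [2+2+2] assembly of the central ring

## The problem

Agrimol C is an achiral trimer in which a central butyrylphloroglucinol (ring A: C1 butyryl, C2/C4/C6 hydroxyl, C3/C5 arylmethyl) carries, through two CH2 bridges, two identical outer rings (C1' bridge, C2' OH, C3' CH3, C4' OCH3, C5' butyryl, C6' OH). All three benzene rings are hexasubstituted and there is no stereocentre, so the task is one of regiochemistry only. On each outer ring three oxygens must be told apart: two stay free, and the methylated one lies between the methyl and the butyryl group. The fragile part is the pair of diarylmethane bridges between electron-rich phloroglucinols: strong Lewis acids, hot protic acid and alkali open them through quinone-methide-type fragmentation and scramble the rings, and the free polyphenol is easily oxidised. Friedel–Crafts chemistry after bridging is therefore avoided and the last step must be mild. The feature that is exploited is the strict alternation around ring A of carbon-bearing carbons (C1, C3, C5) and oxygen-bearing carbons (C2, C4, C6), which is the pattern of a head-to-tail trimer of three 1-alkoxyalkynes: C1–C2 from an acyl ynol ether, C3–C4 and C5–C6 from two molecules of one arylpropargyl ynol ether. Because the outer rings are identical, one outer building block serves twice.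

## Retrosynthesis

**20 from 19.** Only protecting-group O–C bonds are cut: three tert-butyl ethers on ring A and four methoxymethyl ethers on the outer rings, all acid-labile, so one mild protic treatment ends the synthesis. The neighbouring option, adding the two outer butyryl groups after the bridges exist, would expose the bridged polyphenol to Friedel–Crafts conditions. Carrying all three butyryl groups in 19 avoids this. The forward step must cleave acetals and tert-butyl ethers without touching the bridges. Every ring carbon is substituted and each ring is acyl-deactivated, which helps.

**19 from two molecules of 15 and one of 18.** The bonds C2–C3, C4–C5 and C6–C1 of ring A are cut. Ring A, its three oxygens, its butyryl group and both bridges then arise in one convergent step from a C6 ynone and a one-ring ynol ether. Building ring A first and benzylating it twice would face over-alkylation and the lability named above. All three alkynes carry tert-butoxy, which comes from one commercial alkyne 12 and leaves with acid. A silyl ynol ether made by acetylide oxidation was weighed for the donor alkyne. Its preparation needs strong base in the presence of the aryl ketone, which would force the outer butyryl groups to the end, so it was set aside. The forward reaction must deliver the two-to-one cross-trimer and the head-to-tail orientation.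

**18 from 12 and 7.** The acyl–alkyne bond is cut. The bromomagnesium acetylide 16, made from 12 with EtMgBr, is acylated by Weinreb amide 7. The magnesium chelate 17 holds the reaction at the ketone stage, so the push–pull ynone is reached in one step. The Grignard reagent is preferred here to the lithium acetylide because it is less basic towards the α-hydrogens of 7 and its chelate is the more robust one.

**15 from 11 and 12.** The C(sp3)–C(sp) bond between the benzylic carbon and the alkyne is cut. The lithium acetylide 13 is transmetalated at low temperature to the zinc acetylide 14, and a palladium-catalysed coupling of 14 with benzylic bromide 11 is neutral enough for the aryl ketone and for the ynol ether. The alternative, building a terminal propargyl arene and oxidising its acetylide, needs organolithium chemistry that the ketone would not survive.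

**11 from 10, and 10 from 6 and 7.** The C–Br bond is a functional-group change. The aryl–acyl bond at C5' is cut by directed ortho-metalation: 6 has a single ring hydrogen, flanked by OMe and OMOM, so the site is not in doubt. A Friedel–Crafts butyrylation of the formyl-deactivated diphenol 4 is the neighbouring cut. It risks the methoxy group ortho to the new ketone and is kept as a fallback.

**6 from 5, 4, 3 and 1.** The formyl carbon of 3 serves twice: it becomes the bridge carbon, and it controls the oxygen pattern. In 3 it is flanked by exactly the two methoxy groups that must become free hydroxyls, so chelation-controlled ether cleavage gives 4 and leaves the para methoxy group. Symmetrical 1 has two equivalent free positions, so formylation raises no regiochemical question.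

## Roads not taken

**Alternative 1:** The two C6'–O bonds are cut, leading back to the 6',6''-dideoxy pentaacetate A2. In the forward step Pd(OAc)2 (divalent palladium) and PhI(OCOCF3)2 in trifluoroacetic acid would hydroxylate both C6'–H bonds ortho to the outer ketones and give A1. Deacetylation would follow.
- Merits: each outer ketone has only one ortho C–H, so the site is dictated. Ketone-directed C–H oxygenation is an established reaction type on simple aryl ketones.
- Weak points: the cut simplifies nothing skeletal, since all three rings and both bridges must already exist. The strongly acidic, oxidising medium meets electron-rich diarylmethanes, with risk of benzylic oxidation and bridge cleavage. The ketone is twisted by its ortho substituents, and the C–H to be palladated lies between two substituents. The reaction must succeed twice on one molecule.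
- Comparison: this road is better in that its key reaction type is known. The chosen plan sets against it that the risk is taken at a convergent stage on small alkynes, and that the finished skeleton then sees only a deprotection.

**Alternative 2:** The three C–O bonds of ring A are cut, leading back to the trifluoro ketone A4. Sodium benzyloxide would displace the three fluorides, all ortho or para to the C1 ketone, and give the heptabenzyl ether A3. Hydrogenolysis would finish.
- Merits: every reaction type is precedented, fluoride is the best leaving group for this substitution, and the end game is neutral. In predictability this road is at least equal to the chosen one, and probably better.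
- Weak points: each alkoxy group introduced deactivates the ring for the next displacement. The third substitution on a crowded, twisted dialkoxy aryl ketone needs forcing alkoxide conditions in the presence of three enolisable ketones and two doubly benzylic CH2 groups. Making A4 requires two alkylations of ortho-fluoroaryl metal species with the same labile, electron-rich benzylic halide used here.
- Comparison: the chosen plan sets against it that ring A arrives with its oxygens in place, so no late C–O exchange under strong base is needed, and that the route is shorter.

**Alternative 3:** The C1–C2 bond of ring A is cut, leading back to the methyl 2,4-bis(arylmethyl)-3,5,7-trioxodecanoate A6. A Claisen cyclisation of C6 onto the ester, followed by enolisation, would give A5.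
- Merits: the reaction is biomimetic, needs no transition metal, and the chain fixes the oxygen pattern.
- Weak points: the doubly alkylated tetracarbonyl chain is hard to make and to keep, because aldol closure, pyrone formation and retro-Claisen cleavage compete. A5 lacks both outer butyryl groups, so two Friedel–Crafts acylations and a debenzylation must follow on the bridged polyphenol, the operation judged most dangerous for this skeleton.
- Comparison: the ring closure itself is better precedented than the cyclotrimerisation. The chosen plan sets against it convergence, fewer steps, and the fact that all three butyryl groups enter with the alkynes.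

Key step: step 9

Remark: the target has no stereocentre and the route sets none; the tetrahedral adducts 9 and 17 are racemic and transient. N-Methoxy-N-methylbutanamide 7 is taken as a purchased reagent.

## Route

Step 1
Reactants: 1 2,4,6-trimethoxytoluene
Product: 3 2,4,6-trimethoxy-3-methylbenzaldehyde, via iminium chloride 2 (not isolated)
Conditions: POCl3, DMF, 0 °C → rt; then H2O, 0 °C → rt
Reagents that add atoms: N,N-dimethylformamide, CN(C)C=O; water, O
Why: Vilsmeier–Haack formylation; the two free positions of 1 are equivalent and each lies between two methoxy groups, so one aldehyde should form, and the deactivated product should not react again.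

Step 2
Reactants: 3 2,4,6-trimethoxy-3-methylbenzaldehyde
Product: 4 2,6-dihydroxy-4-methoxy-3-methylbenzaldehyde
Conditions: AlCl3 (4 equiv), CH2Cl2, 0 °C → reflux; then 1 M HCl, 0 °C
Reagents that add atoms: none
Why: Chelation-controlled aryl methyl ether cleavage; aluminium held at the formyl oxygen activates only the two flanking methoxy groups, as in the conversion of 2,6-dimethoxybenzaldehydes into 2,6-dihydroxybenzaldehydes, and the para methoxy group has no such assistance.

Step 3
Reactants: 4 2,6-dihydroxy-4-methoxy-3-methylbenzaldehyde
Product: 5 4-methoxy-2,6-bis(methoxymethoxy)-3-methylbenzaldehyde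
Conditions: NaH, MOMCl, DMF, 0 °C → rt
Reagents that add atoms: chloromethyl methyl ether, COCCl
Why: O-alkylation of the bis-phenoxide (Williamson type); MOM ethers are chosen because they direct the later metalation and leave with the tert-butyl ethers in one acidic step.

Step 4
Reactants: 5 4-methoxy-2,6-bis(methoxymethoxy)-3-methylbenzaldehyde
Product: 6 [4-methoxy-2,6-bis(methoxymethoxy)-3-methylphenyl]methanol
Conditions: NaBH4, MeOH/THF, 0 °C
Reagents that add atoms: none
Why: Hydride reduction of an aryl aldehyde; nothing else in 5 is reducible under these conditions.

Step 5
Reactants: 6 [4-methoxy-2,6-bis(methoxymethoxy)-3-methylphenyl]methanol; 7 N-methoxy-N-methylbutanamide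
Product: 10 1-[3-(hydroxymethyl)-6-methoxy-2,4-bis(methoxymethoxy)-5-methylphenyl]butan-1-one, via dilithio species 8 (not isolated), via tetrahedral adduct 9 (not isolated)
Conditions: n-BuLi (2.3 equiv), TMEDA, THF, −78 → 0 °C; then 7, −78 → 0 °C; aq NH4Cl
Reagents that add atoms: none
Why: Directed ortho-metalation followed by Weinreb acylation; after the alkoxide forms, the only ring hydrogen, flanked by OMe and OMOM, should be removed, and the chelated adduct 9 releases the ketone only on work-up, so no second addition occurs.

Step 6
Reactants: 10 1-[3-(hydroxymethyl)-6-methoxy-2,4-bis(methoxymethoxy)-5-methylphenyl]butan-1-one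
Product: 11 1-[3-(bromomethyl)-6-methoxy-2,4-bis(methoxymethoxy)-5-methylphenyl]butan-1-one
Conditions: CBr4, PPh3, CH2Cl2, −20 → 0 °C; rapid filtration through a short silica pad, used at once
Reagents that add atoms: carbon tetrabromide, BrC(Br)(Br)Br
Why: Appel bromination under neutral conditions that spare the MOM ethers and the ketone; the ring is fully substituted, so the electron-rich benzylic bromide cannot alkylate itself.

Step 7
Reactants: 11 1-[3-(bromomethyl)-6-methoxy-2,4-bis(methoxymethoxy)-5-methylphenyl]butan-1-one; 12 tert-butoxyacetylene
Product: 15 1-[3-(3-tert-butoxyprop-2-yn-1-yl)-6-methoxy-2,4-bis(methoxymethoxy)-5-methylphenyl]butan-1-one, via lithium tert-butoxyacetylide 13 (not isolated), via (tert-butoxyethynyl)zinc chloride 14 (not isolated)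
Conditions: 12, n-BuLi, THF, −78 °C; ZnCl2, −78 → 0 °C; then 11, PdCl2(DPEphos) (5 mol%), THF, 0 °C → rt; aq NaHCO3; Et3N-deactivated silica
Reagents that add atoms: none
Why: Negishi coupling: zerovalent palladium formed in the flask inserts into the benzylic C–Br bond, the alkynyl group is transferred from zinc, and reductive elimination forms the C(sp3)–C(sp) bond. Benzylic halide–alkynylzinc couplings and palladium-catalysed couplings of alkoxyethynylzinc chlorides are both established, and the zinc reagent should leave the hindered aryl ketone alone.

Step 8
Reactants: 12 tert-butoxyacetylene; 7 N-methoxy-N-methylbutanamide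
Product: 18 1-tert-butoxyhex-1-yn-3-one, via (tert-butoxyethynyl)magnesium bromide 16 (not isolated), via tetrahedral adduct 17 (not isolated)
Conditions: EtMgBr, THF, 0 °C → rt; then 7, 0 °C → rt; AcOH, −40 °C, then pH 7 buffer; used without heating
Reagents that add atoms: none
Why: Acylation of an alkynyl Grignard reagent by a Weinreb amide; EtMgBr deprotonates the terminal alkyne as it does ethoxyacetylene, and the magnesium chelate 17 holds until work-up, so no second addition occurs. The cold acidic quench protonates the released amine before it can add to the push–pull ynone.

Step 9
Reactants: 15 1-[3-(3-tert-butoxyprop-2-yn-1-yl)-6-methoxy-2,4-bis(methoxymethoxy)-5-methylphenyl]butan-1-one (2.1 equiv); 18 1-tert-butoxyhex-1-yn-3-one (1 equiv)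
Product: 19 1-[2,4,6-tri-tert-butoxy-3,5-bis({3-butanoyl-4-methoxy-2,6-bis(methoxymethoxy)-5-methylphenyl}methyl)phenyl]butan-1-one
Conditions: [Rh(cod)2]BF4 (10 mol%), rac-BINAP (10 mol%), CH2Cl2, H2 then Ar (catalyst activation); 18, slow addition of 15, rt
Reagents that add atoms: none
Why: Proposed new method: a cationic monovalent rhodium–bisphosphine complex is expected to join ynone 18 and one molecule of 15 by oxidative cyclisation to a rhodacyclopentadiene of trivalent rhodium, insert a second molecule of 15, and close ring A by C–C reductive elimination, forming C2–C3, C4–C5 and C6–C1. The closest known reaction type is the chemo- and regioselective cross-cyclotrimerisation of two electron-rich alkynes with one electron-poor alkyne under [Rh(cod)2]BF4/bisphosphine catalysis, together with regioselective cyclotrimerisations of ynamides and aryl ethynyl ethers; three internal ynol ethers giving a hexasubstituted benzene have not been shown. Ring A is closed in an intermolecular three-component [2+2+2] mode in which all six ring carbons are former alkyne carbons. No stereocentre is formed. The step needs two-to-one chemoselectivity and head-to-tail regiochemistry. Chemoselectivity should follow from donor–acceptor pairing: 18 is the only acceptor, its rhodacycle with a donor alkyne should form faster than a donor–donor one, and 18 is kept as the limiting partner while 15 is added slowly. Regiochemistry should follow from polarisation: each ynol ether is nucleophilic at the carbon remote from oxygen and electrophilic at the oxygen-bearing carbon, and in 18 the carbonyl reinforces this, so every new bond joins a carbon-substituted to an oxygen-substituted carbon. Room temperature is kept so that the tert-butyl ynol ethers do not lose isobutene; the hindered aryl ketones and MOM ethers should be spectators.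

Step 10
Reactants: 19 1-[2,4,6-tri-tert-butoxy-3,5-bis({3-butanoyl-4-methoxy-2,6-bis(methoxymethoxy)-5-methylphenyl}methyl)phenyl]butan-1-one
Product: 20 Agrimol C (1-[3,5-bis({3-butanoyl-2,6-dihydroxy-4-methoxy-5-methylphenyl}methyl)-2,4,6-trihydroxyphenyl]butan-1-one)
Conditions: HCl (3 M in MeOH), THF, rt → 40 °C, under Ar
Reagents that add atoms: none
Why: Acid-catalysed acetal exchange should remove the four MOM groups, and E1 cleavage should remove the three crowded aryl tert-butyl ethers. Every ring carbon is substituted and each ring carries an acyl group, so the released cations find no ring position to alkylate and ipso protonation at the bridges is disfavoured.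

## Compound list

1 | 2,4,6-trimethoxytoluene | Cc1c(OC)cc(OC)cc1OC | starting material
2 | (2,4,6-trimethoxy-3-methylbenzylidene)dimethyliminium chloride (not isolated) | C[N+](C)=Cc1c(OC)c(C)c(OC)cc1OC.[Cl-] | intermediate
3 | 2,4,6-trimethoxy-3-methylbenzaldehyde | O=Cc1c(OC)c(C)c(OC)cc1OC | intermediate
4 | 2,6-dihydroxy-4-methoxy-3-methylbenzaldehyde | O=Cc1c(O)c(C)c(OC)cc1O | intermediate
5 | 4-methoxy-2,6-bis(methoxymethoxy)-3-methylbenzaldehyde | O=Cc1c(OCOC)c(C)c(OC)cc1OCOC | intermediate
6 | [4-methoxy-2,6-bis(methoxymethoxy)-3-methylphenyl]methanol | OCc1c(OCOC)c(C)c(OC)cc1OCOC | intermediate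
7 | N-methoxy-N-methylbutanamide | CCCC(=O)N(C)OC | starting material
8 | lithium [3-lithio-4-methoxy-2,6-bis(methoxymethoxy)-5-methylphenyl]methanolate (not isolated) | [Li+].[O-]Cc1c(OCOC)c(C)c(OC)c([Li])c1OCOC | intermediate
9 | dilithium salt of the N-methoxy-N-methyl hemiaminal from 8 and 7, racemic (not isolated) | CCCC(O[Li])(N(C)OC)c1c(OC)c(C)c(OCOC)c(CO[Li])c1OCOC | intermediate
10 | 1-[3-(hydroxymethyl)-6-methoxy-2,4-bis(methoxymethoxy)-5-methylphenyl]butan-1-one | CCCC(=O)c1c(OC)c(C)c(OCOC)c(CO)c1OCOC | intermediate
11 | 1-[3-(bromomethyl)-6-methoxy-2,4-bis(methoxymethoxy)-5-methylphenyl]butan-1-one | CCCC(=O)c1c(OC)c(C)c(OCOC)c(CBr)c1OCOC | intermediate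
12 | tert-butoxyacetylene | CC(C)(C)OC#C | starting material
13 | lithium tert-butoxyacetylide (not isolated) | [Li]C#COC(C)(C)C | intermediate
14 | (tert-butoxyethynyl)zinc chloride (not isolated) | Cl[Zn]C#COC(C)(C)C | intermediate
15 | 1-[3-(3-tert-butoxyprop-2-yn-1-yl)-6-methoxy-2,4-bis(methoxymethoxy)-5-methylphenyl]butan-1-one | CCCC(=O)c1c(OC)c(C)c(OCOC)c(CC#COC(C)(C)C)c1OCOC | intermediate
16 | (tert-butoxyethynyl)magnesium bromide (not isolated) | Br[Mg]C#COC(C)(C)C | intermediate
17 | bromomagnesium salt of the N-methoxy-N-methyl hemiaminal from 16 and 7, racemic (not isolated) | CCCC(O[Mg]Br)(N(C)OC)C#COC(C)(C)C | intermediate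
18 | 1-tert-butoxyhex-1-yn-3-one | CCCC(=O)C#COC(C)(C)C | intermediate
19 | 1-[2,4,6-tri-tert-butoxy-3,5-bis({3-butanoyl-4-methoxy-2,6-bis(methoxymethoxy)-5-methylphenyl}methyl)phenyl]butan-1-one | CCCC(=O)c1c(OC(C)(C)C)c(Cc2c(OCOC)c(C)c(OC)c(C(=O)CCC)c2OCOC)c(OC(C)(C)C)c(Cc2c(OCOC)c(C)c(OC)c(C(=O)CCC)c2OCOC)c1OC(C)(C)C | intermediate
20 | Agrimol C | CCCC(=O)c1c(O)c(Cc2c(O)c(C)c(OC)c(C(=O)CCC)c2O)c(O)c(Cc2c(O)c(C)c(OC)c(C(=O)CCC)c2O)c1O | target

## Step count and least certain steps

Total: 10 steps. Longest linear sequence: 9 steps (steps 1–7, 9, 10) from 2,4,6-trimethoxytoluene 1.

**Step 9 (key step, new method).**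
- What may go wrong: homotrimerisation of 15; incorporation of two molecules of 18; head-to-head coupling giving regioisomeric arenes; Lewis-acid-induced loss of isobutene from the ynol ethers; failure of the last reductive elimination, which must create a benzene flanked by three tert-butoxy groups.
- Why: nothing but polarisation distinguishes the two ends of each alkyne, and the metal is both catalyst and Lewis acid.
- Fallback (known chemistry, from 10, returning at 20): alcohol 10 is treated with HCl in methanol. This removes both MOM groups and exchanges the benzylic hydroxyl for methoxyl, giving 1-[2,4-dihydroxy-6-methoxy-3-(methoxymethyl)-5-methylphenyl]butan-1-one F1. Two equivalents of F1 are then warmed with commercial 1-(2,4,6-trihydroxyphenyl)butan-1-one F2 in a weakly basic aqueous–organic buffer. F1 loses methanol to an ortho-quinone methide, which the two free ring positions of F2 capture. This is the classical electrophilic bridging of acylphloroglucinols and gives 20 directly.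

**Step 7.**
- What may go wrong: ionisation of the electron-rich benzylic bromide before or during coupling, assisted by ZnCl2, with capture by a neighbouring MOM oxygen or homocoupling; hydration or isobutene loss of the product ynol ether in the presence of zinc salts.
- Fallback (from 12, returning at 15): acetylide 13, made as in step 7, is quenched with Bu3SnCl to give isolable tributyl(tert-butoxyethynyl)stannane F3. F3 is coupled with bromide 11 in a salt-free Stille reaction (Pd(PPh3)4, THF, rt), which removes the Lewis acid and the basic organometallic from the coupling.

**Step 8.**
- What may go wrong: conjugate addition of the liberated N,O-dimethylhydroxylamine to the push–pull ynone during work-up, or retro-ene loss of isobutene giving an acylketene, because the acyl group makes the alkyne both more electrophilic and more prone to hydrogen transfer.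
- Fallback (from 12, returning at 18): the magnesium acetylide 16, made as in step 8, is added to butanal at −20 °C to give racemic 1-tert-butoxyhex-1-yn-3-ol F4, which is oxidised with MnO2 in CH2Cl2 at rt. The ynone is then reached under neutral conditions with no amine present.

**Step 5.**
- What may go wrong: incomplete ring lithiation of the alkoxide, competing lateral lithiation at the aryl methyl group, or enolisation of 7 by the hindered aryllithium, returning 6.
- Fallback (from 4, returning at 10): diphenol 4 is butyrylated at its only free ring position by Friedel–Crafts acylation (butanoyl chloride, TiCl4, CH2Cl2) to give 3-butanoyl-2,6-dihydroxy-4-methoxy-5-methylbenzaldehyde F5. Protection with NaH/MOMCl gives 3-butanoyl-4-methoxy-2,6-bis(methoxymethoxy)-5-methylbenzaldehyde F6. NaBH4 at 0 °C then reduces the aldehyde in preference to the doubly ortho-substituted ketone.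

**Step 10.**
- What may go wrong: acid-promoted opening of the methylene bridges with capture by methanol, or incomplete cleavage of the tert-butyl ethers at a temperature the bridges tolerate.
- Fallback (from 19, returning at 20): the tert-butyl ethers are removed first with trifluoroacetic acid in CH2Cl2 at 0 °C, giving 1-[3,5-bis({3-butanoyl-4-methoxy-2,6-bis(methoxymethoxy)-5-methylphenyl}methyl)-2,4,6-trihydroxyphenyl]butan-1-one F7. The MOM groups of F7 are then removed aprotically with ZnBr2 and 1-propanethiol in CH2Cl2 at 0 °C.

## Further compounds

F1 | step 9 | 1-[2,4-dihydroxy-6-methoxy-3-(methoxymethyl)-5-methylphenyl]butan-1-one | CCCC(=O)c1c(OC)c(C)c(O)c(COC)c1O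
F2 | step 9 | 1-(2,4,6-trihydroxyphenyl)butan-1-one (purchased) | CCCC(=O)c1c(O)cc(O)cc1O
F3 | step 7 | tributyl(tert-butoxyethynyl)stannane | CCCC[Sn](CCCC)(CCCC)C#COC(C)(C)C
F4 | step 8 | 1-tert-butoxyhex-1-yn-3-ol, racemic | CCCC(O)C#COC(C)(C)C
F5 | step 5 | 3-butanoyl-2,6-dihydroxy-4-methoxy-5-methylbenzaldehyde | CCCC(=O)c1c(OC)c(C)c(O)c(C=O)c1O
F6 | step 5 | 3-butanoyl-4-methoxy-2,6-bis(methoxymethoxy)-5-methylbenzaldehyde | CCCC(=O)c1c(OC)c(C)c(OCOC)c(C=O)c1OCOC
F7 | step 10 | 1-[3,5-bis({3-butanoyl-4-methoxy-2,6-bis(methoxymethoxy)-5-methylphenyl}methyl)-2,4,6-trihydroxyphenyl]butan-1-one | CCCC(=O)c1c(O)c(Cc2c(OCOC)c(C)c(OC)c(C(=O)CCC)c2OCOC)c(O)c(Cc2c(OCOC)c(C)c(OC)c(C(=O)CCC)c2OCOC)c1O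
A1 | alternative 1 | Agrimol C pentaacetate with free C6' and C6'' hydroxyls | CCCC(=O)c1c(OC(C)=O)c(Cc2c(O)c(C(=O)CCC)c(OC)c(C)c2OC(C)=O)c(OC(C)=O)c(Cc2c(O)c(C(=O)CCC)c(OC)c(C)c2OC(C)=O)c1OC(C)=O
A2 | alternative 1 | 6',6''-dideoxy-Agrimol C pentaacetate | CCCC(=O)c1c(OC(C)=O)c(Cc2cc(C(=O)CCC)c(OC)c(C)c2OC(C)=O)c(OC(C)=O)c(Cc2cc(C(=O)CCC)c(OC)c(C)c2OC(C)=O)c1OC(C)=O
A3 | alternative 2 | Agrimol C heptabenzyl ether | CCCC(=O)c1c(OCc2ccccc2)c(Cc2c(OCc3ccccc3)c(C)c(OC)c(C(=O)CCC)c2OCc2ccccc2)c(OCc2ccccc2)c(Cc2c(OCc3ccccc3)c(C)c(OC)c(C(=O)CCC)c2OCc2ccccc2)c1OCc1ccccc1
A4 | alternative 2 | ring A 2,4,6-trifluoro analogue of the outer-ring tetrabenzyl ether of Agrimol C | CCCC(=O)c1c(F)c(Cc2c(OCc3ccccc3)c(C)c(OC)c(C(=O)CCC)c2OCc2ccccc2)c(F)c(Cc2c(OCc3ccccc3)c(C)c(OC)c(C(=O)CCC)c2OCc2ccccc2)c1F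
A5 | alternative 3 | Agrimol C lacking both outer butyryl groups, outer hydroxyls as benzyl ethers | CCCC(=O)c1c(O)c(Cc2c(OCc3ccccc3)c(C)c(OC)cc2OCc2ccccc2)c(O)c(Cc2c(OCc3ccccc3)c(C)c(OC)cc2OCc2ccccc2)c1O
A6 | alternative 3 | methyl 2,4-bis{[2,6-bis(benzyloxy)-4-methoxy-3-methylphenyl]methyl}-3,5,7-trioxodecanoate | CCCC(=O)CC(=O)C(Cc1c(OCc2ccccc2)c(C)c(OC)cc1OCc1ccccc1)C(=O)C(Cc1c(OCc2ccccc2)c(C)c(OC)cc1OCc1ccccc1)C(=O)OC
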